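The larch run is flat within scatter from its first reading, with substrate near 85.0 % and target near 13.5 %, and the birch run, with more partner, levels off higher. Where does this flask level off?

| flask | substrate | partner | free catalyst | remark | time |
|---|---|---|---|---|---|
| larch | 0.10 M | 0.12 M | 17 mM | run made earlier |  |
| birch | 0.10 M | 0.50 M | 17 mM | run made earlier |  |
| oak | 0.15 M | 0.25 M | 17 mM | run made earlier |  |
| flask | 0.10 M | 0.250 M | 17 mM |  | 8.0 min |

| run | time / min | substrate / % | target / % |
|---|---|---|---|
| larch | 1.00 | 85.0 | 13.5 |
| larch | 2.00 | 84.4 | 16.4 |
| larch | 3.00 | 83.6 | 13.8 |
| larch | 4.00 | 84.4 | 13.7 |
| larch | 5.00 | 85.8 | 15.0 |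
| birch | 0.417 | 79.1 | 21.8 |
| birch | 1.33 | 76.4 | 23.4 |
| birch | 2.00 | 75.6 | 22.5 |
| birch | 3.00 | 76.0 | 23.4 |
| birch | 5.00 | 78.3 | 22.5 |
| oak | 0.417 | 89.1 | 15.1 |
| oak | 1.33 | 87.5 | 14.3 |
| oak | 2.00 | 85.8 | 12.3 |
| oak | 3.00 | 88.3 | 10.4 |
| oak | 5.00 | 86.6 | 13.7 |

(standard deviation of a reading: 1 percentage point)

- the numbers in the tables scatter with a standard deviation of 1 percentage point
- steps that have been proposed: catalyst intermediate A <-> catalyst intermediate B; catalyst intermediate B <-> released group + catalyst intermediate C; catalyst intermediate D -> free catalyst + target; substrate + catalyst intermediate C -> catalyst intermediate D; partner -> decomposed reagent; partner + free catalyst -> catalyst intermediate A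
- the reaction counts as stopped when no species that holds the substrate changes by six tenths of a point or more over the second half of the time

1. the state of affairs at 8.0 min: stopped, and by what, or still going (it is still moving / all of the substrate has reacted / the partner has run out first / forward and back rates have come level / no working catalyst is left)
2. part of the substrate gone at 8.0 min
3. the target standing at 8.0 min, as a percentage of the substrate charged

1. I average the 5 target readings of each run and turn them into concentrations: c(target) stands at 14.5 mM in larch and 22.7 mM in birch. At its last reading, larch's substrate and target add to 101 %, so I count substrate lost as target formed.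

2. Among the proposed steps, partner has two drains: it decomposes by itself, or it binds free catalyst. One passage through the catalyst gives one target. My zero mark is therefore the one-for-one case, 100 % of the partner becoming target.

3. The oak run has this flask's partner charge and gives 19.7 mM of target, which is 7.90 % of its partner. I call this the partner yield, target formed per partner charged. It belongs to one partner charge, since larch gives 12.1 % and birch 4.54 %.

4. Oak holds more substrate than this flask. As a check, I interpolate on the logarithm of the partner charge between larch and birch, which share this flask's substrate. That gives 18.7 mM, which is 1.00 mM below oak. So, with free catalyst at 17 mM and partner at 0.250 M, I treat the partner yield as nearly indifferent to substrate between 0.10 M and 0.15 M.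

5. For this flask I commit to the partner yield times 0.250 M, divided by 0.10 M: 19.7 % target, with the same conversion. I expect the partner to stop this flask, since larch and birch share substrate and free catalyst and birch, with more partner, stands higher. I expect the stop before 8.0 min, since larch is flat at its first reading, 1.00 min.

The forecast says the partner has run out first, with 18.7 % converted and 18.4 % target, which is lower than my figure. Its ground for the stop: "No catalyst-death step is proposed and the target-forming step is irreversible, so the stop is partner exhaustion, not equilibrium."

    catalyst intermediate A ⇌ catalyst intermediate B (K = 1.70, k = 0.310 /s)
    catalyst intermediate B ⇌ released group + catalyst intermediate C (K = 0.0480 M, k = 1.00 /s)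
    catalyst intermediate D → free catalyst + target (k = 3.10 /s)
    substrate + catalyst intermediate C → catalyst intermediate D (k = 44.0 /M/s)
    partner → decomposed reagent (k = 0.740 /s)
    partner + free catalyst → catalyst intermediate A (k = 12.0 /M/s)

The flask gives 19.9 % target and 19.9 % conversion: the partner has run out first. At 8.00 min, partner, the limiting reagent here although its charge of 0.250 M exceeds the 0.10 M of substrate, stands at 0 % of its charge, less than substrate at 80 %. The flask's partner yield is 7.96 %. Carrying the oak value of 7.90 % to the neighbour flask, which differs by holding 0.17 M of substrate, gives 11.6 % target, and that neighbour stands at 11.8 %.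

Readings and results were generated by integration with made-up constants; the scatter is artificial.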